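Numbering: ring A = catechol on C2; ring B = dihydrofuran (O1, C2, C3, C3a, C7a); ring C = fused 2-pyranone (C3a, C4, O5, C6, C7, C7a); ring D = pendant 4-hydroxy-2-pyranone (O1'–C6', bound to C3 through C6'); ring E = catechol of the styryl arm.
Cuts: first ring D (C5'–C6' and O1'–C2'), back to a C3 carboxylic acid whose carboxyl carbon is C6'; then C3–C3a of ring B; then O1–C2; last the two aryl–CH=CH bonds.
Enabling feature: C6' is bound to C3 and stands 1,3 to C3a, the nucleophilic enol-ether carbon of ring C next to O1. If C6' is re-bound to C3a as a ketone, a six-membered 2-aryl-2,3-dihydropyran-4-one results (O1–C2–C3–C6'(=O)–C3a–C7a). Ring B can then be closed by a 1,2-shift of C3a from C6' to C3 (oxidative ring contraction), which also sets C3 and expels C6' at the acid level that ring D needs.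
The temporary ring opens to a 3-cinnamoyl-4-hydroxy-6-styryl-2-pyranone, that is dehydroacetic acid (ring C, bought) plus two molecules of one protected 3,4-dihydroxybenzaldehyde.
Forward: both arms by a twofold condensation, the temporary ring by oxa-Michael closure, ring B by contraction, ring D from the acid and 2,2,6-trimethyl-1,3-dioxin-4-one (acylketene cyclisation), then loss of four pivalates.
Stereochemistry: C2 comes from a catalytic asymmetric oxa-Michael closure. C3 follows from C2 by anti attack of trivalent iodine and inversion in the shift (trans). C3 stays epimerisable later, but trans is the stable arrangement.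

Key step: step 4

Assumption: the (R)-configured phosphoramide of step 3 is taken to give the (2S) ketone 6; if the sense of induction is the opposite, the (S)-catalyst is used and nothing else changes.
Abbreviations: Piv = pivaloyl; Ar = 3,4-bis(pivaloyloxy)phenyl. The target as drawn is trans-(2S,3S).

Step 1
Reactants: 1 3,4-dihydroxybenzaldehyde
Product: 2 3,4-bis(pivaloyloxy)benzaldehyde
Conditions: t-BuCOCl (2.3 equiv), Et3N, DMAP (cat.), CH2Cl2, 0 °C to rt
Reagents that add atoms: pivaloyl chloride, CC(C)(C)C(=O)Cl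
Why: Plain O-acylation of both phenols should give hindered, electron-withdrawing aryl esters that tolerate amine catalysis, acid and oxidant and later lower the migratory aptitude of ring A.

Step 2
Reactants: 2 3,4-bis(pivaloyloxy)benzaldehyde (2.2 equiv), 3 dehydroacetic acid (3-acetyl-4-hydroxy-6-methyl-2H-pyran-2-one)
Product: 5 3-[(E)-3-Ar-prop-2-enoyl]-6-[(E)-2-Ar-ethenyl]-4-hydroxy-2H-pyran-2-one, via monocinnamoyl pyranone 4 (not isolated)
Conditions: piperidine (0.3 equiv), AcOH (0.3 equiv), toluene, reflux, azeotropic removal of water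
Reagents that add atoms: none
Why: A twofold Claisen–Schmidt condensation should take place first at the acetyl methyl group of the tricarbonyl unit and then at the vinylogously acidified 6-methyl group, both double bonds forming as the conjugated E isomers.

Step 3
Reactants: 5 3-[(E)-3-Ar-prop-2-enoyl]-6-[(E)-2-Ar-ethenyl]-4-hydroxy-2H-pyran-2-one
Product: 6 (2S)-2-Ar-7-[(E)-2-Ar-ethenyl]-2,3-dihydro-4H,5H-pyrano[4,3-b]pyran-4,5-dione
Conditions: (R)-N-triflyl phosphoramide of 3,3'-bis(2,4,6-triisopropylphenyl)-BINOL (10 mol %), 4 Å molecular sieves, toluene, −20 °C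
Reagents that add atoms: none
Why: Proposed new method: the anion of the enolic 4-OH spreads its charge over the tricarbonyl unit and switches the enone off, so the 6-endo-trig oxa-Michael closure should run through the neutral enol and a protonated ketone; a chiral N-triflyl phosphoramide can provide this bifunctionally (N–H to the cinnamoyl oxygen, P=O to the enol O–H), so that O1–C2 forms inside a chiral hydrogen-bonded pair and sets C2. The closest known types are the Brønsted-acid catalysed asymmetric intramolecular hetero-Michael cyclisation of 2'-amino- and 2'-hydroxychalcones and the achiral acid-induced closure of 3-alkenoyl-4-hydroxy-2-pyranones; the electron-poor aryl group favours the closed form and the low temperature should keep the reverse reaction slow.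

Step 4
Reactants: 6 (2S)-2-Ar-7-[(E)-2-Ar-ethenyl]-2,3-dihydro-4H,5H-pyrano[4,3-b]pyran-4,5-dione
Product: 9 methyl (2S,3S)-2-Ar-6-[(E)-2-Ar-ethenyl]-4-oxo-2,3-dihydro-4H-furo[3,2-c]pyran-3-carboxylate, via methyl enol ether 7 (not isolated), via iodane ketal 8 (not isolated)
Conditions: PhI(OAc)2 (1.2 equiv), HC(OMe)3, conc. H2SO4 (0.2 equiv), 0 °C to rt
Reagents that add atoms: trimethyl orthoformate, COC(OC)OC; (diacetoxyiodo)benzene, CC(=O)OI(OC(C)=O)c1ccccc1 (atoms only in intermediate 8)
Why: Acid and HC(OMe)3 turn the ketone (C4 of 6, the later C6') into methyl enol ether 7; PhI(OAc)2 then attacks C3 on the face away from the pseudo-equatorial C2 aryl group and methanol adds to C4, giving ketal 8 with an equatorial C3–iodine bond. This bond is antiperiplanar to the ring bond C4–C4a (C4a is the later C3a), so the C4a=C8a enol-ether π bond displaces iodobenzene from C3 in a 3-exo-tet attack, and the spiro-cyclopropyl cation, stabilised by O1 and by the ring oxygen of ring C, opens under the push of the two methoxy groups to a dimethoxycarbenium ion that loses a methyl group to acetate and gives ester 9. The closest known reaction type is the oxidative ring contraction (1,2-aryl shift, quasi-Favorskii type) of 2-arylchroman-4-ones with PhI(OAc)2 or Tl(NO3)3 in trimethyl orthoformate, which gives methyl trans-2-aryl-2,3-dihydrobenzofuran-3-carboxylates. Ring B is thus closed by contraction of the six-membered ring through a 1,2-shift, not by a direct 5-(enolendo) attack of C3a, which would be stereoelectronically poor. C2 is untouched, and C3 is controlled by C2 because iodine enters anti to the aryl group and is replaced with inversion, which places the ester carbon trans to the aryl group, (2S,3S). The step needs migration of C4a rather than of the C2 aryl group or loss of the C2 hydrogen, which the equatorial leaving group and the electron-poor bis(pivaloyloxy)phenyl ring should secure; it also needs attack at the enol ether rather than at the styryl double bond, which is deactivated by ring C and by its own acylated aryl group.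

Step 5
Reactants: 9 methyl (2S,3S)-2-Ar-6-[(E)-2-Ar-ethenyl]-4-oxo-2,3-dihydro-4H-furo[3,2-c]pyran-3-carboxylate
Product: 11 (2S,3S)-2-Ar-6-[(E)-2-Ar-ethenyl]-4-oxo-2,3-dihydro-4H-furo[3,2-c]pyran-3-carboxylic acid, via trimethylstannyl ester 10 (not isolated)
Conditions: Me3SnOH (5 equiv), ClCH2CH2Cl, 70 °C; then 5 % aq. HCl
Reagents that add atoms: trimethyltin hydroxide, C[Sn](C)(C)O
Why: Nearly neutral tin-hydroxide ester cleavage should free the acid without opening ring B or ring C as alkali would, and the shielded pivalates should react more slowly than the methyl ester.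

Step 6
Reactants: 11 (2S,3S)-2-Ar-6-[(E)-2-Ar-ethenyl]-4-oxo-2,3-dihydro-4H-furo[3,2-c]pyran-3-carboxylic acid, 12 2,2,6-trimethyl-4H-1,3-dioxin-4-one
Product: 15 6-{2-[(2S,3S)-2-Ar-6-[(E)-2-Ar-ethenyl]-4-oxo-2,3-dihydro-4H-furo[3,2-c]pyran-3-yl]-2-oxoethyl}-2,2-dimethyl-4H-1,3-dioxin-4-one, via acid chloride 13 (not isolated), via lithium dienolate 14 (not isolated)
Conditions: (COCl)2, DMF (cat.), CH2Cl2, 0 °C, then evaporation; 12 and LiN(SiMe3)2 (2.2 equiv each), THF, −78 °C, then 13; aq. NH4Cl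
Reagents that add atoms: oxalyl chloride, O=C(Cl)C(=O)Cl (chlorine of 13 only); lithium hexamethyldisilazide, [Li+].C[Si](C)(C)[N-][Si](C)(C)C (lithium of 14 only)
Why: γ-C-Acylation of the dioxinone dienolate with an acid chloride (vinylogous Claisen condensation) forms C5'–C6', and C3, if it passes through a ketene or enolate, should be reprotonated to the more stable trans arrangement under the control of C2.

Step 7
Reactants: 15 the keto-dioxinone of step 6
Product: 17 (2S,3S)-2-Ar-6-[(E)-2-Ar-ethenyl]-3-(4-hydroxy-2-oxo-2H-pyran-6-yl)-2,3-dihydro-4H-furo[3,2-c]pyran-4-one (hypholomine B tetrapivalate), via acylketene 16 (not isolated)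
Conditions: toluene, 110 °C
Reagents that add atoms: none
Why: Thermal retro-[4+2] loss of acetone from the dioxinone gives an acylketene that is captured by the enol oxygen of the C6' ketone, a neutral and well-used entry to 6-substituted 4-hydroxy-2-pyranones that leaves both stereocenters alone.

Step 8
Reactants: 17 hypholomine B tetrapivalate
Product: 18 hypholomine B, (2S,3S)
Conditions: K2CO3 (6 equiv), degassed MeOH, argon, 0 °C to rt; then 1 M HCl to pH 3
Reagents that add atoms: none
Why: Base-mediated transesterification of the four activated aryl esters should free the catechols, while ring D is shielded as its enolate, ring-opening of ring B (reverse 5-endo-trig) is stereoelectronically slow, and any epimerisation at C3 leads back to trans.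

Compound list
1 | 3,4-dihydroxybenzaldehyde | O=Cc1ccc(O)c(O)c1 | starting material
2 | 3,4-bis(pivaloyloxy)benzaldehyde | O=Cc1ccc(OC(=O)C(C)(C)C)c(OC(=O)C(C)(C)C)c1 | intermediate
3 | dehydroacetic acid | CC(=O)c1c(O)cc(C)oc1=O | starting material
4 | 3-[(E)-3-Ar-prop-2-enoyl]-4-hydroxy-6-methyl-2H-pyran-2-one | Cc1cc(O)c(C(=O)/C=C/c2ccc(OC(=O)C(C)(C)C)c(OC(=O)C(C)(C)C)c2)c(=O)o1 | intermediate
5 | 3-[(E)-3-Ar-prop-2-enoyl]-6-[(E)-2-Ar-ethenyl]-4-hydroxy-2H-pyran-2-one | O=C(/C=C/c1ccc(OC(=O)C(C)(C)C)c(OC(=O)C(C)(C)C)c1)c1c(O)cc(/C=C/c2ccc(OC(=O)C(C)(C)C)c(OC(=O)C(C)(C)C)c2)oc1=O | intermediate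
6 | (2S)-2-Ar-7-[(E)-2-Ar-ethenyl]-2,3-dihydro-4H,5H-pyrano[4,3-b]pyran-4,5-dione | O=C1C[C@@H](c2ccc(OC(=O)C(C)(C)C)c(OC(=O)C(C)(C)C)c2)Oc2cc(/C=C/c3ccc(OC(=O)C(C)(C)C)c(OC(=O)C(C)(C)C)c3)oc(=O)c12 | intermediate
7 | (2S)-2-Ar-7-[(E)-2-Ar-ethenyl]-4-methoxy-2H,5H-pyrano[4,3-b]pyran-5-one | COC1=C[C@@H](c2ccc(OC(=O)C(C)(C)C)c(OC(=O)C(C)(C)C)c2)Oc2cc(/C=C/c3ccc(OC(=O)C(C)(C)C)c(OC(=O)C(C)(C)C)c3)oc(=O)c12 | intermediate
8 | (2R,3R)-3-[acetoxy(phenyl)-λ3-iodanyl]-2-Ar-7-[(E)-2-Ar-ethenyl]-4,4-dimethoxy-3,4-dihydro-2H,5H-pyrano[4,3-b]pyran-5-one (iodine trans to Ar; the C2 descriptor changes by priority only) | COC1(OC)[C@H](I(OC(C)=O)c2ccccc2)[C@@H](c2ccc(OC(=O)C(C)(C)C)c(OC(=O)C(C)(C)C)c2)Oc2cc(/C=C/c3ccc(OC(=O)C(C)(C)C)c(OC(=O)C(C)(C)C)c3)oc(=O)c12 | intermediate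
9 | methyl (2S,3S)-2-Ar-6-[(E)-2-Ar-ethenyl]-4-oxo-2,3-dihydro-4H-furo[3,2-c]pyran-3-carboxylate (trans) | COC(=O)[C@H]1c2c(cc(/C=C/c3ccc(OC(=O)C(C)(C)C)c(OC(=O)C(C)(C)C)c3)oc2=O)O[C@@H]1c1ccc(OC(=O)C(C)(C)C)c(OC(=O)C(C)(C)C)c1 | intermediate
10 | trimethylstannyl ester of acid 11 | C[Sn](C)(C)OC(=O)[C@H]1c2c(cc(/C=C/c3ccc(OC(=O)C(C)(C)C)c(OC(=O)C(C)(C)C)c3)oc2=O)O[C@@H]1c1ccc(OC(=O)C(C)(C)C)c(OC(=O)C(C)(C)C)c1 | intermediate
11 | (2S,3S)-2-Ar-6-[(E)-2-Ar-ethenyl]-4-oxo-2,3-dihydro-4H-furo[3,2-c]pyran-3-carboxylic acid | OC(=O)[C@H]1c2c(cc(/C=C/c3ccc(OC(=O)C(C)(C)C)c(OC(=O)C(C)(C)C)c3)oc2=O)O[C@@H]1c1ccc(OC(=O)C(C)(C)C)c(OC(=O)C(C)(C)C)c1 | intermediate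
12 | 2,2,6-trimethyl-4H-1,3-dioxin-4-one | CC1=CC(=O)OC(C)(C)O1 | starting material
13 | acid chloride of 11, (2S,3S) | O=C(Cl)[C@H]1c2c(cc(/C=C/c3ccc(OC(=O)C(C)(C)C)c(OC(=O)C(C)(C)C)c3)oc2=O)O[C@@H]1c1ccc(OC(=O)C(C)(C)C)c(OC(=O)C(C)(C)C)c1 | intermediate
14 | lithium 2,2-dimethyl-6-methylidene-6H-1,3-dioxin-4-olate | C=C1C=C([O-])OC(C)(C)O1.[Li+] | intermediate
15 | 6-{2-[(2S,3S)-2-Ar-6-[(E)-2-Ar-ethenyl]-4-oxo-2,3-dihydro-4H-furo[3,2-c]pyran-3-yl]-2-oxoethyl}-2,2-dimethyl-4H-1,3-dioxin-4-one | CC1(C)OC(=O)C=C(CC(=O)[C@H]2c3c(cc(/C=C/c4ccc(OC(=O)C(C)(C)C)c(OC(=O)C(C)(C)C)c4)oc3=O)O[C@@H]2c2ccc(OC(=O)C(C)(C)C)c(OC(=O)C(C)(C)C)c2)O1 | intermediate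
16 | acylketene from 15 (5-substituted 3,5-dioxopent-1-en-1-one), (2S,3S) | O=C=CC(=O)CC(=O)[C@H]1c2c(cc(/C=C/c3ccc(OC(=O)C(C)(C)C)c(OC(=O)C(C)(C)C)c3)oc2=O)O[C@@H]1c1ccc(OC(=O)C(C)(C)C)c(OC(=O)C(C)(C)C)c1 | intermediate
17 | hypholomine B tetrapivalate, (2S,3S) | O=c1cc(O)cc([C@H]2c3c(cc(/C=C/c4ccc(OC(=O)C(C)(C)C)c(OC(=O)C(C)(C)C)c4)oc3=O)O[C@@H]2c2ccc(OC(=O)C(C)(C)C)c(OC(=O)C(C)(C)C)c2)o1 | intermediate
18 | hypholomine B, (2S,3S) | O=c1cc(O)cc([C@H]2c3c(cc(/C=C/c4ccc(O)c(O)c4)oc3=O)O[C@@H]2c2ccc(O)c(O)c2)o1 | target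

Total step count: 8. Longest linear sequence: 8 (1 to 18).

Steps most likely to fail

Step 3. What may go wrong is poor facial selectivity in the closure and loss of configuration through reversible ring opening (retro-oxa-Michael) under the same acid. The fallback replaces catalysis by resolution and uses known chemistry only. It sets out from 5, which is closed with CF3CO2H in CH2Cl2 to the racemic ketone F1. The conditions of steps 4 and 5 are applied to the racemate and give the racemic trans methyl ester F2 and then the racemic trans acid F3. Crystallisation with 1-phenylethylamine (the enantiomer that gives the less soluble salt of the wanted acid) should give the diastereomerically pure ammonium salt F4 of the (2S,3S) acid. Acidification brings the material back to the route at 11.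

Step 4. What may go wrong is migration of the C2 aryl group in place of C4a, elimination to the fully unsaturated pyranone, or acid-induced ionisation of the O1–C2 bond with loss of configuration. In the fallback the leaving group is installed and purified in a separate, non-oxidative operation, and the shift is triggered by a halophilic silver salt under nearly neutral conditions. It sets out from 6. CuBr2 in EtOAc/CHCl3 should give the trans-3-bromo ketone F5. HC(OMe)3 and TsOH convert it into the bromo dimethyl ketal F6. AgBF4 in MeOH then induces the known silver-assisted 1,2-shift of α-bromo ketals, and the route is rejoined at 9.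

Step 6. What may go wrong is proton transfer instead of acylation, attack of the strongly basic dienolate on the pivalates, or base-induced opening of ring B. The fallback avoids any base in the C–C bond formation. It sets out from acid chloride 13, which is treated in CH2Cl2 from −78 °C to rt with 1-methoxy-1,3-bis(trimethylsilyloxy)buta-1,3-diene F7 (made from methyl acetoacetate by two successive silylations). Acylation at the terminal carbon should give the methyl 3,5-dioxopentanoate F8. DBU in toluene then closes ring D with loss of methanol, and the route is rejoined at 17.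

Further compounds
F1 | step 3 | racemic 2-Ar-7-[(E)-2-Ar-ethenyl]-2,3-dihydro-4H,5H-pyrano[4,3-b]pyran-4,5-dione | O=C1CC(c2ccc(OC(=O)C(C)(C)C)c(OC(=O)C(C)(C)C)c2)Oc2cc(/C=C/c3ccc(OC(=O)C(C)(C)C)c(OC(=O)C(C)(C)C)c3)oc(=O)c12
F2 | step 3 | racemic trans methyl ester (9 together with its (2R,3R) enantiomer; SMILES of the latter) | COC(=O)[C@@H]1c2c(cc(/C=C/c3ccc(OC(=O)C(C)(C)C)c(OC(=O)C(C)(C)C)c3)oc2=O)O[C@H]1c1ccc(OC(=O)C(C)(C)C)c(OC(=O)C(C)(C)C)c1
F3 | step 3 | racemic trans acid (11 together with its (2R,3R) enantiomer; SMILES of the latter) | OC(=O)[C@@H]1c2c(cc(/C=C/c3ccc(OC(=O)C(C)(C)C)c(OC(=O)C(C)(C)C)c3)oc2=O)O[C@H]1c1ccc(OC(=O)C(C)(C)C)c(OC(=O)C(C)(C)C)c1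
F4 | step 3 | 1-phenylethylammonium salt of the (2S,3S) acid 11 (amine stereochemistry not shown) | [O-]C(=O)[C@H]1c2c(cc(/C=C/c3ccc(OC(=O)C(C)(C)C)c(OC(=O)C(C)(C)C)c3)oc2=O)O[C@@H]1c1ccc(OC(=O)C(C)(C)C)c(OC(=O)C(C)(C)C)c1.CC([NH3+])c1ccccc1
F5 | step 4 | (2R,3R)-3-bromo-2-Ar-7-[(E)-2-Ar-ethenyl]-2,3-dihydro-4H,5H-pyrano[4,3-b]pyran-4,5-dione (bromine trans to Ar) | O=C1[C@H](Br)[C@@H](c2ccc(OC(=O)C(C)(C)C)c(OC(=O)C(C)(C)C)c2)Oc2cc(/C=C/c3ccc(OC(=O)C(C)(C)C)c(OC(=O)C(C)(C)C)c3)oc(=O)c12
F6 | step 4 | (2R,3R)-3-bromo-2-Ar-7-[(E)-2-Ar-ethenyl]-4,4-dimethoxy-3,4-dihydro-2H,5H-pyrano[4,3-b]pyran-5-one | COC1(OC)[C@H](Br)[C@@H](c2ccc(OC(=O)C(C)(C)C)c(OC(=O)C(C)(C)C)c2)Oc2cc(/C=C/c3ccc(OC(=O)C(C)(C)C)c(OC(=O)C(C)(C)C)c3)oc(=O)c12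
F7 | step 6 | 1-methoxy-1,3-bis(trimethylsilyloxy)buta-1,3-diene | COC(O[Si](C)(C)C)=CC(=C)O[Si](C)(C)C
F8 | step 6 | methyl 5-[(2S,3S)-2-Ar-6-[(E)-2-Ar-ethenyl]-4-oxo-2,3-dihydro-4H-furo[3,2-c]pyran-3-yl]-3,5-dioxopentanoate | COC(=O)CC(=O)CC(=O)[C@H]1c2c(cc(/C=C/c3ccc(OC(=O)C(C)(C)C)c(OC(=O)C(C)(C)C)c3)oc2=O)O[C@@H]1c1ccc(OC(=O)C(C)(C)C)c(OC(=O)C(C)(C)C)c1
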